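## Structural features

The target is a 3,3'-linked biflavanone. Two 5,7-dihydroxychroman-4-one units, each a pyranone ring fused to a phloroglucinol-type ring (ring A and ring A'), are joined by the single bond C3–C3'. Unit A carries a 4-methoxyphenyl group at C2 and unit B a 4-hydroxyphenyl group at C2'; this one methyl ether is the only constitutional difference between the halves. The four stereocentres C2, C3, C3' and C2' are contiguous and have the configuration (2S,3S,3'S,2'R): the aryl group and the C3 substituent are cis in unit A (the less stable arrangement) and trans in unit B. C3 and C3' are each alpha to a ketone and beta to an aryloxy group, so acid or base can epimerise them (cis to trans in unit A) or open the pyranone rings by retro-oxa-Michael reaction, which would also scramble C2 and C2'. The benzylic C2–O1 and C2'–O1' bonds and the five free phenols add to the sensitivity. The real difficulty is to create the cis C2–C3 relationship of unit A late, under neutral conditions, and on the correct face with respect to the trans unit B already present. The key step exploits that C2 of unit A, without the C2–C3 bond, is the benzylic CH2 of a 4-methoxybenzyl ether on O1 of ring A, six atoms from C3 (C3, C4, C4a, C8a, O1, C2), so a carbenoid at C3 can insert into one of its C–H bonds and close the pyranone ring.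

## Logic of the disconnections

19 to 18. Five benzylic O–C bonds are cut: three benzyl ethers on unit B and two 4-methoxybenzyl ethers on O5 and O7 of unit A. Every phenol is thereby masked by a group that falls in one neutral hydrogenolysis, which spares the aryl methyl ether and the cis ketone. The gain is a non-acidic, phenol-free substrate for the carbenoid step. The demand is that hydrogenolysis leaves the ring bonds C2–O1 and C2'–O1' intact.

18 to 17. The C2–C3 bond of unit A is cut. This opens its pyranone ring and removes two stereocentres: C3 becomes a diazo carbon and C2 the CH2 of an ether on O1. It is the one bond whose formation can be kinetic, neutral and cis-selective. Both ortho oxygens of ring A in 17 carry the same ether, so insertion at either gives 18 and no separate protecting group is needed at O5. The demand is that insertion beats 1,2-hydride shift, ylide formation and arene attack, and occurs cis and on the right face relative to C3'.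

17 to 14. The C3=N bond is cut, which leaves a methylene between C3' and the ring A ketone. The diazo group tolerates little and is therefore put in last. The gain is a plain 1,4-diketone. The forward step (through 15 and 16) must enolise C3 and not C3', cold enough that unit B does not open.

14 to 12 and 6. The C3–C3' bond is cut between the alpha carbon of a ketone and a bromomethyl ketone. This is the convergent cut: it separates the two phloroglucinol-derived halves. The trans relationship in unit B follows from attack anti to the C2' aryl group. The demand is that 13 alkylates faster than it opens or exchanges protons with 6.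

12 to 10 and 11. The C2'–aryl bond is cut. A catalytic asymmetric conjugate addition sets C2', the one stereocentre from which the other three are derived, and the precursor is a flat, achiral chromone. The demand is high enantioselectivity on an electron-rich 5-alkoxychromone without addition to the product ketone.

10 to 8, and 8 to 1 and 7. The O1'–C2' bond and the one-carbon unit C2' are removed (through 9), then two benzyl O–C bonds. This reduces unit B to a commercial acetophenone. In the forward direction the hydrogen-bonded ortho hydroxyl of 1 must stay free when only two equivalents of 7 are used.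

6 to 4, 4 to 3, and 3 to 1 and 2. The C–Br bond is cut, then the three 4-methoxybenzyl O–C bonds in two stages. Bromination must occur at the side chain and not on four electron-rich rings, which is why it passes through 5. The etherification is divided because the last hydroxyl is hydrogen-bonded to the ketone: two equivalents of 2 react under mild conditions and the third needs a more forcing stage.

## Other disconnections considered

Alternative 1: The cut goes through C2–C3 and C2'–C3' together, with a temporary two-carbon bridge between C2 and C2'. Cyclohexene A1 would form from diene A2 and dienophile A3 in a Diels–Alder reaction under a chiral Lewis acid chelated by the imide, for instance Cu(OTf)2 with a bis(oxazoline) ligand.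
- In its favour: one concerted, suprafacial step would fix all four stereocentres. With E geometry in A2 and A3 and the imide endo, ring cleavage would give exactly cis unit A (aroyl half) and trans unit B (imide half). In stereocentre economy and predictability of mechanism this is better than the chosen plan, which sets the centres in three separate events.
- Against it: the regiochemistry of the unsymmetrical diene A2 rests only on the small electronic difference between its pivaloyloxy- and benzyloxy-substituted aryl groups. After A1, the ring alkene must be cleaved, two epimerisable alpha-aryl aldehydes (each beta to a carbonyl) turned into C–O bonds with retention, the fluoroarene closed by nucleophilic aromatic substitution, the imide converted into the second aryl ketone and ring, and the pivalate exchanged for methyl.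
- Comparison: the key step is mechanistically more reliable, but A1 is structurally far from the target. The chosen plan needs one step after 18. This plan needs many, several of them oxidative and poorly tolerated by the electron-rich rings, so in step economy it is clearly worse.

Alternative 2: The cut removes O1'–C8a', C4'–C4a' and O1'–C2', the whole pyranone ring of unit B around a preformed unit A. Fluoride would release aryne A7 from silylaryl triflate A6. The carboxylate of acid A5 would add, the aryl anion would take over the acyl group, and the phenoxide would close onto C2' to give A4.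
- In its favour: the plan is convergent, and the regiochemistry of the 3,5-dialkoxy aryne A7 matches the need (oxygen meta to the alkoxy group, acyl group next to it). C4 of unit A is a silyl ether in A5 and A4, so the cis unit has no enolisable centre during the basic step. On that point it is better than the chosen plan, where cis unit A is an enolisable ketone from the moment it forms. In convergence the two plans are equal.
- Against it: cis unit A must be made beforehand by other means, so the central stereochemical problem is moved, not solved. C2' and C3' would arise in an oxa-Michael addition and a protonation; only the trans preference within unit B is predictable, not the face relative to unit A. Acyl transfer at the alpha-branched acid A5 is hindered.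
- Comparison: structurally A4 is close to the target but holds C4 at the wrong oxidation level. The mechanism is ionic and reversible, where the chosen step is kinetic and irreversible. Three steps would follow A4 (desilylation, oxidation at C4, hydrogenolysis) against one after 18.

Alternative 3: The cut is O1'–C2' alone. In phenol A9 the 4-hydroxybenzyl group on C3' would be dehydrogenated by DDQ to quinone methide A10, and the ortho phenol of ring A' would add to C2' in a 6-endo closure to give A8.
- In its favour: it uses the one free 4-hydroxyphenyl group that distinguishes unit B from unit A, so that position needs no protecting group. It needs no diazo compound and no rhodium, which in safety and cost is better than the chosen plan. One hydrogenolysis would follow A8, equal to the chosen plan.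
- Against it: unit A in A9 contains the anisyl-bearing C2–H, itself a para-methoxybenzylic ether C–H of the kind that the oxidant attacks, so chemoselectivity is doubtful. Cis unit A must again be made first and carried as an enolisable ketone through the preparation of A9, whose C3' lies between two carbonyl-bearing carbons.
- Comparison: structurally it closes the easier trans ring and leaves the harder cis ring unsolved. Mechanistically C2' would be set only by the thermodynamic trans preference, which is adequate for unit B. In step economy after the key step the two plans are equal, but the route to A9 is longer than the route to 17.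

Key step: step 9

Remark on stereochemical sense: the (R) diphosphine in step 6 is assumed to deliver the (2'R) centre; if the sense is the reverse, the mirror-image ligand is used without other change. The enantiomer of the dirhodium carboxylate in step 9 is chosen so that it delivers the (2S,3S) centres.

Remark on the precursor: all three oxygens of ring A carry 4-methoxybenzyl ethers. The two ortho ethers are equivalent sites for insertion, and no silyl ether or separate desilylation is needed. The descriptors are (2R,3S) for 14 and 17 and (2S,3S,2'R,3'S) for 18 and 19.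

## Route

Step 1
Reactants: 1 1-(2,4,6-trihydroxyphenyl)ethanone; 2 4-methoxybenzyl chloride
Product: 3 1-[2-hydroxy-4,6-bis(4-methoxybenzyloxy)phenyl]ethanone
Conditions: 2 (2.1 equiv), K2CO3, NaI (cat.), acetone, reflux
Reagents that add atoms: 4-methoxybenzyl chloride (second equivalent of 2), COc1ccc(CCl)cc1
Why: Williamson ether synthesis in which two molecules of 2 are incorporated; the para and one ortho hydroxyl react, and the remaining ortho hydroxyl, hydrogen-bonded to the ketone, should stay free under these mild conditions.

Step 2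
Reactants: 3 1-[2-hydroxy-4,6-bis(4-methoxybenzyloxy)phenyl]ethanone; 2 4-methoxybenzyl chloride
Product: 4 1-[2,4,6-tris(4-methoxybenzyloxy)phenyl]ethanone
Conditions: 2 (1.3 equiv), K2CO3, Bu4NI (cat.), DMF, 60 °C
Reagents that add atoms: none
Why: Williamson ether synthesis; a polar aprotic solvent, iodide catalysis and gentle heating should break the chelate and alkylate the last, hydrogen-bonded hydroxyl with one further molecule of 2.

Step 3
Reactants: 4 1-[2,4,6-tris(4-methoxybenzyloxy)phenyl]ethanone
Product: 6 2-bromo-1-[2,4,6-tris(4-methoxybenzyloxy)phenyl]ethanone, via silyl enol ether 5 (not isolated)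
Conditions: Me3SiOTf, Et3N, CH2Cl2, 0 °C; then N-bromosuccinimide, −78 → 0 °C
Reagents that add atoms: N-bromosuccinimide, O=C1CCC(=O)N1Br
Why: Soft enolisation of the methyl ketone followed by electrophilic bromination of the silyl enol ether, which at −78 °C should be much faster than bromination of the electron-rich rings; the medium stays non-acidic, so the benzylic ethers survive.

Step 4
Reactants: 1 1-(2,4,6-trihydroxyphenyl)ethanone; 7 benzyl bromide
Product: 8 1-[2,4-bis(benzyloxy)-6-hydroxyphenyl]ethanone
Conditions: 7 (2.05 equiv), K2CO3, acetone, reflux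
Reagents that add atoms: benzyl bromide (second equivalent of 7), BrCc1ccccc1
Why: Williamson ether synthesis in which two molecules of 7 are incorporated; the para and one ortho hydroxyl react, and the second ortho hydroxyl, hydrogen-bonded to the ketone, should remain free.

Step 5
Reactants: 8 1-[2,4-bis(benzyloxy)-6-hydroxyphenyl]ethanone
Product: 10 5,7-bis(benzyloxy)-4H-chromen-4-one, via enaminone 9 (not isolated)
Conditions: Me2NCH(OMe)2, toluene, 95 °C; then aq. HCl (2 M), CH2Cl2, 40 °C
Reagents that add atoms: N,N-dimethylformamide dimethyl acetal, COC(OC)N(C)C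
Why: Condensation of the methyl ketone with the formamide acetal gives the enaminone; acid then triggers 6-endo addition of the phenol and loss of dimethylamine, the standard chromone synthesis from 2-hydroxyacetophenones.

Step 6
Reactants: 10 5,7-bis(benzyloxy)-4H-chromen-4-one; 11 4-(benzyloxy)phenylboronic acid
Product: 12 (2R)-5,7-bis(benzyloxy)-2-[4-(benzyloxy)phenyl]chroman-4-one
Conditions: [Rh(OH)(cod)]2 (1.5 mol%), (R)-MeO-F12-BIPHEP (3.3 mol%), toluene/H2O, 30 °C
Reagents that add atoms: none
Why: Hayashi–Miyaura asymmetric 1,4-addition of an arylboronic acid to a chromone: the aryl complex of monovalent rhodium adds to the enone face selected by the atropisomeric diphosphine (2,2'-bis[bis(3,4,5-trifluorophenyl)phosphino]-6,6'-dimethoxybiphenyl) and water releases the ketone, which sets C2' as R. The electron-poor ligand makes conjugate addition fast enough that the product ketone should not be arylated at carbonyl.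

Step 7
Reactants: 12 (2R)-5,7-bis(benzyloxy)-2-[4-(benzyloxy)phenyl]chroman-4-one; 6 2-bromo-1-[2,4,6-tris(4-methoxybenzyloxy)phenyl]ethanone
Product: 14 (2R,3S)-5,7-bis(benzyloxy)-2-[4-(benzyloxy)phenyl]-3-{2-oxo-2-[2,4,6-tris(4-methoxybenzyloxy)phenyl]ethyl}chroman-4-one, via lithium enolate 13 (not isolated)
Conditions: LiN(SiMe3)2 (1.05 equiv), THF, −78 °C; then 6, DMPU, −78 → −40 °C; AcOH, −78 °C
Reagents that add atoms: none
Why: SN2 alkylation of a ketone enolate by an alpha-bromo ketone; the electrophile approaches C3' anti to the C2' aryl group, which sets C3' as S (2,3-trans, also the stable isomer). Low temperature keeps the enolate from opening by retro-oxa-Michael reaction, and the shielded, electron-rich carbonyl of 6 disfavours carbonyl addition.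

Step 8
Reactants: 14 (2R,3S)-5,7-bis(benzyloxy)-2-[4-(benzyloxy)phenyl]-3-{2-oxo-2-[2,4,6-tris(4-methoxybenzyloxy)phenyl]ethyl}chroman-4-one
Product: 17 (2R,3S)-5,7-bis(benzyloxy)-2-[4-(benzyloxy)phenyl]-3-{1-diazo-2-oxo-2-[2,4,6-tris(4-methoxybenzyloxy)phenyl]ethyl}chroman-4-one, via lithium enolate 15 (not isolated), via trifluoroacetyl diketone 16 (not isolated)
Conditions: LiN(SiMe3)2 (1.1 equiv), THF, −78 °C; CF3CO2CH2CF3, −78 °C; aq. NH4Cl; then 4-AcNHC6H4SO2N3, Et3N, H2O, MeCN, 0 °C → rt
Reagents that add atoms: 4-acetamidobenzenesulfonyl azide, CC(=O)Nc1ccc(S(=O)(=O)N=[N+]=[N-])cc1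
Why: Detrifluoroacetylative (Regitz-type deacylative) diazo transfer: the bulky amide should remove a proton kinetically from the unhindered C3 methylene and not from the C3' methine, the enolate is trifluoroacetylated, and the activated diketone takes the diazo group from the sulfonyl azide with loss of the trifluoroacetyl group as a sulfonamide. The amine stage is too mild to open unit B, and any epimerisation at C3' returns to the trans isomer.

Step 9
Reactants: 17 (2R,3S)-5,7-bis(benzyloxy)-2-[4-(benzyloxy)phenyl]-3-{1-diazo-2-oxo-2-[2,4,6-tris(4-methoxybenzyloxy)phenyl]ethyl}chroman-4-one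
Product: 18 (2S,3S)-3-{(2R,3S)-5,7-bis(benzyloxy)-2-[4-(benzyloxy)phenyl]-4-oxochroman-3-yl}-5,7-bis(4-methoxybenzyloxy)-2-(4-methoxyphenyl)chroman-4-one
Conditions: Rh2(PTTL)4 (2 mol%, enantiomer giving 18), toluene/CH2Cl2, −78 → −30 °C, slow addition of 17
Reagents that add atoms: none
Why: The paddlewheel carboxylate of divalent rhodium (dirhodium tetrakis[N-phthaloyl-tert-leucinate]) takes N2 from the diazo group and gives an electrophilic carbenoid at C3, which inserts through a three-centre, hydride-transfer-like transition state into a benzylic C–H bond of an ortho 4-methoxybenzyl ether and so joins C2 to C3. The closest known reaction type is the dirhodium-carboxylate-catalysed intramolecular C–H insertion of 1-(2-alkoxyphenyl)-2-diazo ketones next to the ether oxygen, which gives 2-substituted chroman-4-ones with a kinetic preference for the 2,3-cis isomer. The pyranone ring of unit A closes as a six-membered ring by 1,6-insertion; the usual 1,5 site is the ether oxygen itself, so no five-membered carbocycle can form. C3 is set in the same event as C2: in the compact transition state the anisyl group on the reacting carbon and the flavanonyl group on the carbenoid carbon both turn away from the carboxylate wall and end on the same face of the new ring (cis), and the neutral, non-enolising medium preserves this kinetic result. The absolute sense at C2 and C3 (which diastereotopic benzylic hydrogen is replaced, which carbenoid face is used) is set by the chiral phthalimido-tert-leucinate pocket acting together with the neighbouring C3' centre, so a matched pair is needed. Chemoselectivity is needed against 1,2-hydride shift from C3', oxonium ylide formation with Stevens shift of the anisylmethyl group, and attack on the 4-benzyloxyphenyl ring; the substrate favours insertion because the target C–H bond is activated twice (ether oxygen and para-methoxyphenyl), the C3'–H bond is a poor hydride donor next to the C4' carbonyl, and the ether oxygen, conjugated to the aroyl group, is a weak ylide donor. Bulky carboxylate ligands and low temperature slow the hydride shift further. The two ortho ethers of ring A are identical and exchange by rotation about the aryl–carbonyl bond, so insertion at either gives the same product.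

Step 10
Reactants: 18 (2S,3S)-3-{(2R,3S)-5,7-bis(benzyloxy)-2-[4-(benzyloxy)phenyl]-4-oxochroman-3-yl}-5,7-bis(4-methoxybenzyloxy)-2-(4-methoxyphenyl)chroman-4-one
Product: 19 (2S,3S)-3-[(2R,3S)-5,7-dihydroxy-2-(4-hydroxyphenyl)-4-oxochroman-3-yl]-5,7-dihydroxy-2-(4-methoxyphenyl)chroman-4-one
Conditions: H2 (1 atm), Pd/C (10% Pd), EtOAc/MeOH, rt; filtration, no base
Reagents that add atoms: none
Why: Hydrogenolysis of three benzyl and two 4-methoxybenzyl aryl ethers under neutral conditions; primary benzylic ethers should cleave well before the secondary, ring-bound C2–O1 and C2'–O1' bonds, and no acid or base is present to epimerise C3 of the cis unit.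

## Compound list

1 | 1-(2,4,6-trihydroxyphenyl)ethanone | CC(=O)c1c(O)cc(O)cc1O | starting material
2 | 4-methoxybenzyl chloride | COc1ccc(CCl)cc1 | starting material
3 | 1-[2-hydroxy-4,6-bis(4-methoxybenzyloxy)phenyl]ethanone | CC(=O)c1c(O)cc(OCc2ccc(OC)cc2)cc1OCc1ccc(OC)cc1 | intermediate
4 | 1-[2,4,6-tris(4-methoxybenzyloxy)phenyl]ethanone | CC(=O)c1c(OCc2ccc(OC)cc2)cc(OCc2ccc(OC)cc2)cc1OCc1ccc(OC)cc1 | intermediate
5 | trimethyl({1-[2,4,6-tris(4-methoxybenzyloxy)phenyl]ethenyl}oxy)silane (silyl enol ether of 4) | C=C(O[Si](C)(C)C)c1c(OCc2ccc(OC)cc2)cc(OCc2ccc(OC)cc2)cc1OCc1ccc(OC)cc1 | intermediate (not isolated)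
6 | 2-bromo-1-[2,4,6-tris(4-methoxybenzyloxy)phenyl]ethanone | BrCC(=O)c1c(OCc2ccc(OC)cc2)cc(OCc2ccc(OC)cc2)cc1OCc1ccc(OC)cc1 | intermediate
7 | benzyl bromide | BrCc1ccccc1 | starting material
8 | 1-[2,4-bis(benzyloxy)-6-hydroxyphenyl]ethanone | CC(=O)c1c(O)cc(OCc2ccccc2)cc1OCc1ccccc1 | intermediate
9 | (E)-1-[2,4-bis(benzyloxy)-6-hydroxyphenyl]-3-(dimethylamino)prop-2-en-1-one | CN(C)/C=C/C(=O)c1c(O)cc(OCc2ccccc2)cc1OCc1ccccc1 | intermediate (not isolated)
10 | 5,7-bis(benzyloxy)-4H-chromen-4-one | O=c1ccoc2cc(OCc3ccccc3)cc(OCc3ccccc3)c12 | intermediate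
11 | 4-(benzyloxy)phenylboronic acid | OB(O)c1ccc(OCc2ccccc2)cc1 | starting material
12 | (2R)-5,7-bis(benzyloxy)-2-[4-(benzyloxy)phenyl]chroman-4-one | O=C1C[C@H](c2ccc(OCc3ccccc3)cc2)Oc2cc(OCc3ccccc3)cc(OCc3ccccc3)c12 | intermediate
13 | lithium (2R)-5,7-bis(benzyloxy)-2-[4-(benzyloxy)phenyl]-2H-chromen-4-olate (lithium enolate of 12) | [Li]OC1=C[C@H](c2ccc(OCc3ccccc3)cc2)Oc2cc(OCc3ccccc3)cc(OCc3ccccc3)c12 | intermediate (not isolated)
14 | (2R,3S)-5,7-bis(benzyloxy)-2-[4-(benzyloxy)phenyl]-3-{2-oxo-2-[2,4,6-tris(4-methoxybenzyloxy)phenyl]ethyl}chroman-4-one | COc1ccc(COc2cc(OCc3ccc(OC)cc3)cc(OCc3ccc(OC)cc3)c2C(=O)C[C@@H]2C(=O)c3c(OCc4ccccc4)cc(OCc4ccccc4)cc3O[C@H]2c2ccc(OCc3ccccc3)cc2)cc1 | intermediate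
15 | lithium enolate of 14 at C3=C4 of the ring A ketone (double-bond geometry immaterial; unit B unchanged, 2R,3S) | COc1ccc(COc2cc(OCc3ccc(OC)cc3)cc(OCc3ccc(OC)cc3)c2C(O[Li])=C[C@@H]2C(=O)c3c(OCc4ccccc4)cc(OCc4ccccc4)cc3O[C@H]2c2ccc(OCc3ccccc3)cc2)cc1 | intermediate (not isolated)
16 | (2R,3S)-5,7-bis(benzyloxy)-2-[4-(benzyloxy)phenyl]-3-{4,4,4-trifluoro-1,3-dioxo-1-[2,4,6-tris(4-methoxybenzyloxy)phenyl]butan-2-yl}chroman-4-one (epimers at the new carbon, partly enolised) | COc1ccc(COc2cc(OCc3ccc(OC)cc3)cc(OCc3ccc(OC)cc3)c2C(=O)C(C(=O)C(F)(F)F)[C@@H]2C(=O)c3c(OCc4ccccc4)cc(OCc4ccccc4)cc3O[C@H]2c2ccc(OCc3ccccc3)cc2)cc1 | intermediate (not isolated)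
17 | (2R,3S)-5,7-bis(benzyloxy)-2-[4-(benzyloxy)phenyl]-3-{1-diazo-2-oxo-2-[2,4,6-tris(4-methoxybenzyloxy)phenyl]ethyl}chroman-4-one | COc1ccc(COc2cc(OCc3ccc(OC)cc3)cc(OCc3ccc(OC)cc3)c2C(=O)C(=[N+]=[N-])[C@@H]2C(=O)c3c(OCc4ccccc4)cc(OCc4ccccc4)cc3O[C@H]2c2ccc(OCc3ccccc3)cc2)cc1 | intermediate
18 | (2S,3S)-3-{(2R,3S)-5,7-bis(benzyloxy)-2-[4-(benzyloxy)phenyl]-4-oxochroman-3-yl}-5,7-bis(4-methoxybenzyloxy)-2-(4-methoxyphenyl)chroman-4-one | COc1ccc([C@H]2Oc3cc(OCc4ccc(OC)cc4)cc(OCc4ccc(OC)cc4)c3C(=O)[C@H]2[C@@H]2C(=O)c3c(OCc4ccccc4)cc(OCc4ccccc4)cc3O[C@H]2c2ccc(OCc3ccccc3)cc2)cc1 | intermediate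
19 | (2S,3S)-3-[(2R,3S)-5,7-dihydroxy-2-(4-hydroxyphenyl)-4-oxochroman-3-yl]-5,7-dihydroxy-2-(4-methoxyphenyl)chroman-4-one | COc1ccc([C@H]2Oc3cc(O)cc(O)c3C(=O)[C@H]2[C@@H]2C(=O)c3c(O)cc(O)cc3O[C@H]2c2ccc(O)cc2)cc1 | target

## Step count and least certain steps

Total: 10 steps. Longest linear sequence: 7 steps (steps 4 to 10: 1 → 8 → 10 → 12 → 14 → 17 → 18 → 19; the other branch, steps 1, 2, 3 and 7 to 10, is equally long).

Step 9 (key step). What may go wrong: loss of stereocontrol, either closure to the 2,3-trans ring or insertion on the wrong face relative to C3', because the catalyst and the C3' centre may be mismatched and the C3–C3' bond rotates freely. Second in likelihood is diversion of the carbenoid by 1,2-hydride shift from C3', by ylide formation with Stevens shift, or by attack on the nearby aryl ring. The two catalyst enantiomers and carboxamidate ligands would be screened first. Fallback: C3 is set by kinetic protonation instead of by the insertion, with the C4' ketone masked so that C3 is the only enolisable carbon. It sets out from 14 and returns at 18. NaBH4 (MeOH/THF, 0 °C) should reduce only the flavanone ketone, the twisted and hindered ring A ketone being inert, to the C4' alcohol F1, and Et3SiOTf with 2,6-lutidine gives the triethylsilyl ether F2. LiN(SiMe3)2 and CF3CO2CH2CF3 as in step 8 give the trifluoroacetyl diketone F3, and 4-AcNHC6H4SO2N3 with Et3N gives the masked diazo ketone F4. Rhodium-catalysed insertion (catalyst enantiomer as required), now asked to control only C2, gives the silyl-protected biflavanone, either directly as the cis isomer F7 or as the 2,3-trans isomer F5. In the latter case LiN(SiMe3)2 at −78 °C converts it into the lithium enolate F6, which 2,6-di-tert-butyl-4-methylphenol should protonate on the face opposite the C2 anisyl group to give the cis isomer F7. Bu4NF buffered with AcOH (THF, 0 °C) gives the hydroxy biflavanone F8, and Dess–Martin periodinane (NaHCO3, CH2Cl2) gives 18.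

Step 8. What may go wrong: deprotonation at C3' instead of C3 (the C3' hydrogen is axial and alpha to a conjugated ketone). This would lead to opening of unit B by retro-oxa-Michael reaction with erosion of C2', or during the amine stage to enolisation towards a vinyl-diazo tautomer that cyclises to a pyrazole. Fallback: the C4' ketone is masked during diazo transfer. It sets out from 14 and returns at 17. It passes through the C4' alcohol F1, the triethylsilyl ether F2 and the trifluoroacetyl diketone F3 to the masked diazo ketone F4 as under step 9. Bu4NF buffered with AcOH (THF, 0 °C) then gives the diazo alcohol F9, and Dess–Martin periodinane (NaHCO3, CH2Cl2) gives 17.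

Step 7. What may go wrong: opening of the enolate by expulsion of the aryloxide (racemisation at C2' after reclosure) and proton transfer from the acidic methylene of 6 to the enolate, which stops the alkylation. Fallback: radical alkylation without a free enolate. It sets out from 12 and returns at 14. Me3SiOTf and Et3N (CH2Cl2, 0 °C) give the trimethylsilyl enol ether F10. With 6, Ir(ppy)3 (1 mol%) and blue light in MeCN, the alpha-keto radical formed by one-electron reduction of 6 should add to C3' anti to the aryl group; oxidation of the resulting alpha-silyloxy radical and loss of the silyl group give 14.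

Step 6. What may go wrong: slow conjugate addition or low enantioselectivity with the electron-rich 5-alkoxychromone, accompanied by protodeboronation of 11. Fallback: classical ring construction followed by kinetic resolution. It sets out from 8 and returns at 12. Claisen–Schmidt condensation of 8 with 4-benzyloxybenzaldehyde (KOH, EtOH) gives the 2'-hydroxychalcone F11, and NaOAc in refluxing EtOH closes it to the racemic flavanone F12. Asymmetric transfer hydrogenation with RuCl(p-cymene)(TsDPEN) in HCO2H/Et3N, using the catalyst antipode that reduces the (2S) ketone, should leave 12 unreduced beside the separable cis-flavan-4-ol F13.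

Step 10. What may go wrong: hydrogenolytic opening of the pyranone rings at the benzylic C2–O1 bond (activated by the para-methoxy group) or at C2'–O1', or incomplete cleavage of the hindered ethers at O5 and O5'. Fallback: Lewis-acid dealkylation in place of hydrogenation. It sets out from 18 and returns at 19. BCl3 with pentamethylbenzene as cation scavenger (CH2Cl2, −78 °C) should cleave benzyl and 4-methoxybenzyl aryl ethers and spare the aryl methyl ether at that temperature. This fallback makes no new compound (F0).

## Further compounds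

F1 | step 9 | C4' alcohol of 14: 2-{5,7-bis(benzyloxy)-2-[4-(benzyloxy)phenyl]-4-hydroxychroman-3-yl}-1-[2,4,6-tris(4-methoxybenzyloxy)phenyl]ethanone, C2'/C3' as in 14, C4' epimers | COc1ccc(COc2cc(OCc3ccc(OC)cc3)cc(OCc3ccc(OC)cc3)c2C(=O)C[C@@H]2C(O)c3c(OCc4ccccc4)cc(OCc4ccccc4)cc3O[C@H]2c2ccc(OCc3ccccc3)cc2)cc1
F2 | step 9 | triethylsilyl ether of F1 at O4' | COc1ccc(COc2cc(OCc3ccc(OC)cc3)cc(OCc3ccc(OC)cc3)c2C(=O)C[C@@H]2C(O[Si](CC)(CC)CC)c3c(OCc4ccccc4)cc(OCc4ccccc4)cc3O[C@H]2c2ccc(OCc3ccccc3)cc2)cc1
F3 | step 9 | trifluoroacetyl diketone: F2 with a trifluoroacetyl group on C3 (epimers at C3 and C4', partly enolised) | COc1ccc(COc2cc(OCc3ccc(OC)cc3)cc(OCc3ccc(OC)cc3)c2C(=O)C(C(=O)C(F)(F)F)[C@@H]2C(O[Si](CC)(CC)CC)c3c(OCc4ccccc4)cc(OCc4ccccc4)cc3O[C@H]2c2ccc(OCc3ccccc3)cc2)cc1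
F4 | step 9 | masked diazo ketone: 17 with a triethylsilyloxy group (C4' epimers) in place of the C4' ketone | COc1ccc(COc2cc(OCc3ccc(OC)cc3)cc(OCc3ccc(OC)cc3)c2C(=O)C(=[N+]=[N-])[C@@H]2C(O[Si](CC)(CC)CC)c3c(OCc4ccccc4)cc(OCc4ccccc4)cc3O[C@H]2c2ccc(OCc3ccccc3)cc2)cc1
F5 | step 9 | 2,3-trans isomer of the silyl-protected biflavanone: C3 epimer of F7 (unit A 2S,3R; C4' epimers) | COc1ccc([C@H]2Oc3cc(OCc4ccc(OC)cc4)cc(OCc4ccc(OC)cc4)c3C(=O)[C@@H]2[C@@H]2C(O[Si](CC)(CC)CC)c3c(OCc4ccccc4)cc(OCc4ccccc4)cc3O[C@H]2c2ccc(OCc3ccccc3)cc2)cc1
F6 | step 9 | lithium enolate of F5 at C3=C4 of unit A (C2 and unit B unchanged) | COc1ccc([C@H]2Oc3cc(OCc4ccc(OC)cc4)cc(OCc4ccc(OC)cc4)c3C(O[Li])=C2[C@@H]2C(O[Si](CC)(CC)CC)c3c(OCc4ccccc4)cc(OCc4ccccc4)cc3O[C@H]2c2ccc(OCc3ccccc3)cc2)cc1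
F7 | step 9 | cis isomer of the silyl-protected biflavanone: 18 with a triethylsilyloxy group (C4' epimers) in place of the C4' ketone | COc1ccc([C@H]2Oc3cc(OCc4ccc(OC)cc4)cc(OCc4ccc(OC)cc4)c3C(=O)[C@H]2[C@@H]2C(O[Si](CC)(CC)CC)c3c(OCc4ccccc4)cc(OCc4ccccc4)cc3O[C@H]2c2ccc(OCc3ccccc3)cc2)cc1
F8 | step 9 | hydroxy biflavanone: 18 with a hydroxyl group (C4' epimers) in place of the C4' ketone | COc1ccc([C@H]2Oc3cc(OCc4ccc(OC)cc4)cc(OCc4ccc(OC)cc4)c3C(=O)[C@H]2[C@@H]2C(O)c3c(OCc4ccccc4)cc(OCc4ccccc4)cc3O[C@H]2c2ccc(OCc3ccccc3)cc2)cc1
F9 | step 8 | diazo alcohol: 17 with a hydroxyl group (C4' epimers) in place of the C4' ketone | COc1ccc(COc2cc(OCc3ccc(OC)cc3)cc(OCc3ccc(OC)cc3)c2C(=O)C(=[N+]=[N-])[C@@H]2C(O)c3c(OCc4ccccc4)cc(OCc4ccccc4)cc3O[C@H]2c2ccc(OCc3ccccc3)cc2)cc1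
F10 | step 7 | {(2R)-5,7-bis(benzyloxy)-2-[4-(benzyloxy)phenyl]-2H-chromen-4-yl}oxy(trimethyl)silane | C[Si](C)(C)OC1=C[C@H](c2ccc(OCc3ccccc3)cc2)Oc2cc(OCc3ccccc3)cc(OCc3ccccc3)c12
F11 | step 6 | (E)-1-[2,4-bis(benzyloxy)-6-hydroxyphenyl]-3-[4-(benzyloxy)phenyl]prop-2-en-1-one | O=C(/C=C/c1ccc(OCc2ccccc2)cc1)c1c(O)cc(OCc2ccccc2)cc1OCc1ccccc1
F12 | step 6 | racemic 5,7-bis(benzyloxy)-2-[4-(benzyloxy)phenyl]chroman-4-one | O=C1CC(c2ccc(OCc3ccccc3)cc2)Oc2cc(OCc3ccccc3)cc(OCc3ccccc3)c12
F13 | step 6 | (2S,4S)-5,7-bis(benzyloxy)-2-[4-(benzyloxy)phenyl]chroman-4-ol (2,4-cis) | O[C@H]1C[C@@H](c2ccc(OCc3ccccc3)cc2)Oc2cc(OCc3ccccc3)cc(OCc3ccccc3)c12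
F0 | step 10 | none | none
A1 | alternative 1 | 3-{[6-(2,4-bis(benzyloxy)-6-fluorobenzoyl)-2-(4-benzyloxyphenyl)-5-(4-pivaloyloxyphenyl)cyclohex-3-en-1-yl]carbonyl}oxazolidin-2-one; both aryl groups and the imide carbonyl mutually cis, aroyl group trans to them | CC(C)(C)C(=O)Oc1ccc([C@H]2C=C[C@@H](c3ccc(OCc4ccccc4)cc3)[C@@H](C(=O)N3CCOC3=O)[C@@H]2C(=O)c2c(F)cc(OCc3ccccc3)cc2OCc2ccccc2)cc1
A2 | alternative 1 | 4-[(1E,3E)-4-(4-benzyloxyphenyl)buta-1,3-dien-1-yl]phenyl pivalate | CC(C)(C)C(=O)Oc1ccc(/C=C/C=C/c2ccc(OCc3ccccc3)cc2)cc1
A3 | alternative 1 | 3-{(E)-4-[2,4-bis(benzyloxy)-6-fluorophenyl]-4-oxobut-2-enoyl}oxazolidin-2-one | O=C(/C=C/C(=O)N1CCOC1=O)c1c(F)cc(OCc2ccccc2)cc1OCc1ccccc1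
A4 | alternative 2 | protected target with C4 of unit A as triisopropylsilyl ether: (2R,3S)-5,7-bis(benzyloxy)-2-(4-benzyloxyphenyl)-3-[(2S,3S,4S)-5,7-bis(benzyloxy)-2-(4-methoxyphenyl)-4-(triisopropylsilyloxy)chroman-3-yl]chroman-4-one | COc1ccc([C@H]2Oc3cc(OCc4ccccc4)cc(OCc4ccccc4)c3[C@@H](O[Si](C(C)C)(C(C)C)C(C)C)[C@H]2[C@@H]2C(=O)c3c(OCc4ccccc4)cc(OCc4ccccc4)cc3O[C@H]2c2ccc(OCc3ccccc3)cc2)cc1
A5 | alternative 2 | (E)-3-(4-benzyloxyphenyl)-2-[(2S,3S,4S)-5,7-bis(benzyloxy)-2-(4-methoxyphenyl)-4-(triisopropylsilyloxy)chroman-3-yl]prop-2-enoic acid | COc1ccc([C@H]2Oc3cc(OCc4ccccc4)cc(OCc4ccccc4)c3[C@@H](O[Si](C(C)C)(C(C)C)C(C)C)[C@H]2/C(=C\c2ccc(OCc3ccccc3)cc2)C(=O)O)cc1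
A6 | alternative 2 | 3,5-bis(benzyloxy)-2-(trimethylsilyl)phenyl trifluoromethanesulfonate | C[Si](C)(C)c1c(OCc2ccccc2)cc(OCc2ccccc2)cc1OS(=O)(=O)C(F)(F)F
A7 | alternative 2 | 3,5-bis(benzyloxy)benzyne | C1(OCc2ccccc2)=CC(OCc2ccccc2)=CC#C1
A8 | alternative 3 | tetrabenzyl ether of the target with the 4-hydroxyphenyl group free: (2S,3S)-5,7-bis(benzyloxy)-3-[(2R,3S)-5,7-bis(benzyloxy)-2-(4-hydroxyphenyl)-4-oxochroman-3-yl]-2-(4-methoxyphenyl)chroman-4-one | COc1ccc([C@H]2Oc3cc(OCc4ccccc4)cc(OCc4ccccc4)c3C(=O)[C@H]2[C@@H]2C(=O)c3c(OCc4ccccc4)cc(OCc4ccccc4)cc3O[C@H]2c2ccc(O)cc2)cc1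
A9 | alternative 3 | (2S,3S)-5,7-bis(benzyloxy)-3-{(2R)-1-[2,4-bis(benzyloxy)-6-hydroxyphenyl]-3-(4-hydroxyphenyl)-1-oxopropan-2-yl}-2-(4-methoxyphenyl)chroman-4-one | COc1ccc([C@H]2Oc3cc(OCc4ccccc4)cc(OCc4ccccc4)c3C(=O)[C@H]2[C@@H](Cc2ccc(O)cc2)C(=O)c2c(O)cc(OCc3ccccc3)cc2OCc2ccccc2)cc1
A10 | alternative 3 | para-quinone methide from A9: the 4-hydroxybenzyl group replaced by a (4-oxocyclohexa-2,5-dien-1-ylidene)methyl group, other centres as in A9 | COc1ccc([C@H]2Oc3cc(OCc4ccccc4)cc(OCc4ccccc4)c3C(=O)[C@H]2[C@@H](C=C2C=CC(=O)C=C2)C(=O)c2c(O)cc(OCc3ccccc3)cc2OCc2ccccc2)cc1
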